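Two colleagues disagree about one curve. The question is how much of the free monomer sits in chains after the set time, as the initiator charge goes up.

all flasks: free monomer 0.050 M
- Friday's: initiator 0.010 mM; run made earlier
- Thursday's: initiator 0.067 mM; run made earlier
- midnight: initiator 0.020 mM; time 10 h
- dawn: initiator 0.030 mM; time 10 h
- winter: initiator 0.040 mM; time 10 h
- spring: initiator 0.060 mM; time 10 h
- autumn: initiator 0.10 mM; time 10 h

| Friday's: time / h | Friday's: monomer in chains / % | Thursday's: time / h | Thursday's: monomer in chains / % |
|---|---|---|---|
| 0.417 | 1 | 0.833 | 0 |
| 0.667 | 2 | 1.50 | 3 |
| 1.00 | 0 | 2.50 | 6 |
| 2.00 | 0 | 3.00 | 8 |
| 3.00 | 0 | 4.00 | 7 |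
| 5.00 | 4 | 5.00 | 17 |

(scatter of a reading: 2 percentage points)

- candidate steps: free monomer + initiator -> living end + monomer in chains; free monomer + living end -> monomer in chains + living end; free monomer -> decomposition product
- "hardly changes" means that all values lie within two and a half points (for a concentration: within two and a half percent of the largest)

- amount of monomer in chains at the end, in percent of the free monomer charged for midnight, dawn, winter, spring, autumn, in this order
- how the row runs (rises all the way / hardly changes / rises, then falls / falls all the way / falls, then rises)

Both take free monomer to enter chains by adding to living ends, so their dispute is about one amount: how many living ends stand in the flask at a given hour.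

Ada says the living ends equal the initiator charge from the start. At a fixed level of living ends, free monomer falls pseudo-first-order, so the fraction in chains climbs on a straight line at first. Her line through the origin of Thursday's readings has a slope of 2.64 % h⁻¹. Scaled by charge, with the bend for monomer used, it gives 7.59% for midnight and 32.6% for autumn.

Ben answers that no living end is charged. In his view they form from initiator and free monomer, so they start at zero and grow with time, at least while the initiator stays near its charge. The fraction in chains then climbs with the square of the time. His number, read from Thursday's run, is 12.4 h, the ramp time: the clock time divided by the ramp time and then squared gives the small fraction in chains at Thursday's initiator charge. Multiply that square by the initiator charge over Thursday's, and the fraction of free monomer left is the exponential of minus the product.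

At 5.00 h on Thursday, Ada's line gives 13.2% and Ben's curve 16.3%, against a reading of 17%. With a scatter of 2 percentage points, the readings lean but do not settle it. Friday's flask, by the ramp time, should hold 2.39% at 5.00 h, and 4% was read.

I commit to Ben's row: 17.6%, 25.2%, 32.1%, 44.1% and 62.0%.

The forecast takes Ada's side on a slope of its own, “Taking living ends ≈ initiator charged”, and reads 9%, 13%, 17%, 25% and 37%, so that the row rises all the way.

The flasks give 17.7%, 25.0%, 31.5%, 42.6% and 58.7%, and the row rises all the way.

    free monomer + initiator → living end + monomer in chains (k = 1.30 M⁻¹ h⁻¹)
    free monomer + living end → monomer in chains + living end, rate k2*[living end]*[free monomer] (k = 3800 M⁻¹ h⁻¹)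
    free monomer → decomposition product (k = 9.70 × 10⁻⁴ h⁻¹)

In midnight the living ends stand at 45.4% of the initiator charge after 10.0 h, and Ada's picture comes near in that flask at 100 h, with 80.5% of the charge, when free monomer is down to 0.430%. At 5.00 h the ramp time gives 4.73% for midnight, where the flask holds 5.35%, and 21.5% for autumn, where it holds 23.4%.

The numbers in the tables come from a simulation from invented constants, and the scatter is random.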